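**Retrosynthetic overview**

1. Target 37 comes from the tetracyclic 15-oxo-7,20-olide 32 by hydrogenolysis, acetylation at O1/O6, α-methylenation at C16 and release of O19.
2. Key disconnection (C8–C15 and C8–C14): 32 comes from the α-diazo δ-lactone 30, which carries a cyclobutanone on the C11–C12 tether. The diazo carbon C8 is inserted into a C(=O)–CH2 bond of the cyclobutanone, which closes ring C and expands the four-membered ring to ring D in one operation.
3. Enabling feature: C8, the bridgehead shared by the lactone ring, ring C and ring D, is the quaternary α-carbon of a β-keto lactone (between lactone C7=O and ring D ketone C15, bonded to CH2-14), and C13 of ring D is tied back to C9 by the C11–C12 ethano unit.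
4. Lactone 27 comes from enone 8 by two α'-functionalisations at C10 (Ir-catalysed branched allylation with carbonate 17 sets C9; formaldehyde aldol sets C10), directed reduction at C1, hydroboration and oxidative lactonisation. Enone 8 comes from a catalytic asymmetric Diels–Alder reaction (C4, C5).
5. Order of ring formation: ring A, then the δ-lactone, then rings C and D together.

Key step: step 20

Remark: kaurane numbering is used throughout, and the SMILES is taken literally; it places C6, C9, O1 and the C4 methyl on one face of ring A (called the upper face) and C19 and C20 on the other.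

**Route**

Step 1
Reactants: 1 2-(benzyloxy)acetaldehyde; 2 2-(triphenylphosphoranylidene)propanal
Product: 3 (E)-4-(benzyloxy)-2-methylbut-2-enal
Conditions: toluene, 80 °C
Reagents that add atoms: none
Why: Wittig olefination with a stabilised formyl ylide should give the (E)-trisubstituted enal under thermodynamic control.

Step 2
Reactants: 3 (E)-4-(benzyloxy)-2-methylbut-2-enal; 4 (E)-1-(dimethylamino)-3-(tert-butyldimethylsilyloxy)buta-1,3-diene
Product: 5 Diels–Alder adduct (amino silyl enol ether aldehyde)
Conditions: (R,R)-[Cr(salen)]SbF6 (5 mol%; salen = N,N'-bis(3,5-di-tert-butylsalicylidene)cyclohexane-1,2-diaminate), 4 Å MS, CH2Cl2, −40 to −20 °C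
Reagents that add atoms: none
Why: Catalytic enantioselective Diels–Alder reaction of a 1-amino-3-siloxy diene with an α-substituted enal; the nucleophilic CH2 terminus bonds to the β-carbon (C5), the E geometry of 3 fixes C6 cis to the C4 methyl and trans to the formyl carbon C19, and the chiral Lewis acid sets the absolute configuration (the catalyst antipode is taken if the facial sense has to be reversed).

Step 3
Reactants: 5 Diels–Alder adduct
Product: 7 ring A enone alcohol, via amino alcohol silyl enol ether 6 (not isolated)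
Conditions: LiAlH4, Et2O, −78 to 0 °C; then 1 M HCl, THF, 0 °C
Reagents that add atoms: none
Why: Hydride reduction of the aldehyde followed by acid hydrolysis of the silyl enol ether and E1cB β-elimination of dimethylamine should give the 4,4-disubstituted cyclohex-2-enone without touching C4 or C5.

Step 4
Reactants: 7 ring A enone alcohol
Product: 8 ring A enone TBDPS ether
Conditions: TBDPSCl, imidazole, DMAP (cat.), DMF, rt to 40 °C
Reagents that add atoms: tert-butyl(chloro)diphenylsilane, CC(C)(C)[Si](Cl)(c1ccccc1)c1ccccc1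
Why: Silylation of the neopentyl primary alcohol gives a robust O19 protecting group that is removed only at the end.

Step 5
Reactants: 9 hexa-1,5-diene; 10 trichloroacetyl chloride
Product: 12 3-(but-3-enyl)-2,2-dichlorocyclobutanone, via dichloroketene 11 (not isolated)
Conditions: Zn–Cu couple, Et2O, sonication, 20–30 °C, diene in excess
Reagents that add atoms: none
Why: Ketene–alkene [2+2] cycloaddition of dichloroketene made by zinc dehalogenation should bond the carbonyl carbon to the terminal CH2, and the excess of diene keeps the reaction at mono-addition.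

Step 6
Reactants: 12 3-(but-3-enyl)-2,2-dichlorocyclobutanone
Product: 13 3-(but-3-enyl)cyclobutanone
Conditions: Zn dust, AcOH, rt to 60 °C
Reagents that add atoms: none
Why: Reductive dechlorination of an α,α-dichloro ketone with zinc is standard and leaves the terminal alkene intact.

Step 7
Reactants: 13 3-(but-3-enyl)cyclobutanone
Product: 14 cis-3-(but-3-enyl)cyclobutanol
Conditions: NaBH4, MeOH, −78 to 0 °C
Reagents that add atoms: none
Why: Borohydride reduction masks the ketone, with hydride entering anti to the 3-substituent to favour the cis alcohol (this centre is oxidised again in step 19, so its configuration is inconsequential).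

Step 8
Reactants: 14 cis-3-(but-3-enyl)cyclobutanol
Product: 15 cis-3-(but-3-enyl)cyclobutyl pivalate
Conditions: t-BuCOCl, pyridine, DMAP (cat.), CH2Cl2, 0 °C to rt
Reagents that add atoms: pivaloyl chloride, CC(C)(C)C(Cl)=O
Why: Esterification gives a base-tolerant ester that is later removed by the hydride used in step 16.

Step 9
Reactants: 15 cis-3-(but-3-enyl)cyclobutyl pivalate; 16 allyl methyl carbonate
Product: 17 (E)-5-[cis-3-(pivaloyloxy)cyclobutyl]pent-2-enyl methyl carbonate
Conditions: second-generation Grubbs catalyst RuCl2(=CHPh)(H2IMes)(PCy3) (3 mol%), 16 (4 equiv), CH2Cl2, 40 °C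
Reagents that add atoms: none
Why: Olefin cross-metathesis of two terminal alkenes with loss of ethylene should give the linear (E)-allylic carbonate under thermodynamic control.

Step 10
Reactants: 8 ring A enone TBDPS ether
Product: 18 cross-conjugated trimethylsilyl dienol ether
Conditions: LiN(i-Pr)2, THF, −78 °C; Me3SiCl
Reagents that add atoms: chlorotrimethylsilane, C[Si](C)(C)Cl
Why: Kinetic α'-deprotonation of the enone (the quaternary C4 excludes γ-deprotonation) and O-silylation fix the enolate regiochemistry at C10.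

Step 11
Reactants: 18 cross-conjugated trimethylsilyl dienol ether; 17 (E)-allylic methyl carbonate
Product: 19 C10-allylated enone
Conditions: [Ir(cod)Cl]2 (2 mol%), (S,S,S)-phosphoramidite L (4 mol%; BINOL-derived N,N-bis(1-phenylethyl)phosphoramidite), CsF (0.4 equiv), ZnF2 (1.5 equiv), DME, 50 °C
Reagents that add atoms: none
Why: Iridium-catalysed asymmetric allylic alkylation of a silyl enol ether should attack the substituted allyl terminus (branched product), so C9 is set by the catalyst (ligand antipode taken if the sense must be reversed), while the C10 epimers converge in step 12.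

Step 12
Reactants: 19 C10-allylated enone
Product: 20 C10-quaternary β-hydroxy enone
Conditions: LiN(i-Pr)2, THF, −78 to −40 °C; CH2O (gas, from cracked paraformaldehyde), −78 °C; aq. NH4Cl
Reagents that add atoms: formaldehyde, C=O
Why: Aldol reaction of the re-formed α'-enolate with formaldehyde, in which the electrophile should enter anti to the pseudo-axial C5 benzyloxymethyl group, places C20 trans to C6 and leaves C9 cis to C6.

Step 13
Reactants: 20 C10-quaternary β-hydroxy enone
Product: 21 1,20-diol
Conditions: Me4NBH(OAc)3, MeCN/AcOH, −30 °C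
Reagents that add atoms: none
Why: Evans–Saksena reduction delivers hydride intramolecularly from the C20 alkoxyborohydride to the C20 face of the C1 carbonyl, which should give the anti-1,3-diol with O1 on the upper face (cis to C9).

Step 14
Reactants: 21 1,20-diol
Product: 22 1,20-O-benzylidene acetal
Conditions: PhCH(OMe)2, camphorsulfonic acid (cat.), CH2Cl2, rt
Reagents that add atoms: benzaldehyde dimethyl acetal, COC(OC)c1ccccc1
Why: Acid-catalysed transacetalisation closes the 1,3-dioxane with the phenyl group equatorial under thermodynamic control.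

Step 15
Reactants: 22 1,20-O-benzylidene acetal
Product: 24 C7 primary alcohol, via B-alkyl-9-BBN 23 (not isolated)
Conditions: 9-BBN, THF, rt to 50 °C; then 3 M NaOH, 30% H2O2, 0 °C
Reagents that add atoms: hydrogen peroxide, OO
Why: Hydroboration–oxidation with a bulky borane should select the monosubstituted vinyl group over the ring alkene and place oxygen on the terminal carbon C7.

Step 16
Reactants: 24 C7 primary alcohol
Product: 25 triol with O1 benzyl ether
Conditions: i-Bu2AlH (6 equiv), CH2Cl2, −78 to 0 °C; aq. Rochelle salt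
Reagents that add atoms: none
Why: Reductive benzylidene acetal opening, in which aluminium coordinates the less hindered primary O20, should leave the benzyl group on the secondary O1 and free the C20 hydroxyl, and the same hydride cleaves the pivalate to the cyclobutanol.

Step 17
Reactants: 25 triol with O1 benzyl ether
Product: 27 7,20-δ-lactone, via lactol 26 (not isolated)
Conditions: TEMPO (0.2 equiv), PhI(OAc)2 (2.5 equiv), CH2Cl2, rt
Reagents that add atoms: none
Why: TEMPO-mediated oxidative lactonisation should oxidise the unhindered C7 primary alcohol first, close the six-membered lactol onto the neopentyl C20 hydroxyl and oxidise it on, while the secondary cyclobutanol reacts much more slowly.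

Step 18
Reactants: 27 7,20-δ-lactone
Product: 29 α-diazo lactone cyclobutanol, via bis(trifluoroacetyl) intermediate 28 (not isolated)
Conditions: LiN(SiMe3)2 (2.3 equiv), THF, −78 °C; CF3CO2CH2CF3 (2.5 equiv); then MeSO2N3, Et3N, H2O, MeCN, rt
Reagents that add atoms: methanesulfonyl azide, CS(=O)(=O)N=[N+]=[N-]
Why: Regitz-type detrifluoroacetylative diazo transfer (Claisen trifluoroacetylation of the lactone enolate, then sulfonyl azide) installs the diazo group at C8, and the transient O-trifluoroacetate of the cyclobutanol is hydrolysed in the same pot.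

Step 19
Reactants: 29 α-diazo lactone cyclobutanol
Product: 30 α-diazo lactone cyclobutanone
Conditions: Dess–Martin periodinane, NaHCO3, CH2Cl2, 0 °C to rt
Reagents that add atoms: none
Why: Dess–Martin oxidation of the secondary alcohol under buffered conditions is compatible with the α-diazo ester and unmasks the ketone only one step before it is used.

Step 20
Reactants: 30 α-diazo lactone cyclobutanone
Product: 32 tetracyclic β-keto lactone, via β-oxido diazonium adduct 31 (not isolated)
Conditions: Sc(OTf)3 (20 mol%), 4 Å MS, CH2Cl2, −40 to 0 °C, slow addition of 30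
Reagents that add atoms: none
Why: Proposed new method: Sc(OTf)3 activates the cyclobutanone carbonyl C15, the nucleophilic diazo carbon C8 adds to it across the C11–C12 tether, and in the β-oxido diazonium 31 a ring CH2 (C14) migrates from C15 to C8 with loss of N2, so the four-membered ring grows to the five-membered ring D while C8 becomes the quaternary β-keto lactone carbon. The closest known reaction type is the Lewis-acid-catalysed Büchner–Curtius–Schlotterbeck (Tiffeneau–Demjanov-type) ring expansion of cyclobutanones with α-alkyl-α-diazo esters, known as an intermolecular process; here it is run intramolecularly with an α-diazo lactone. The C8–C15 bond forms by a 7-exo-trig carbonyl addition (transient bicyclo[4.1.1]octane), and the 1,2-shift then contracts this seven-membered ring to the six-membered ring C (C8–C9–C11–C12–C13–C14) and expands the cyclobutanone to ring D, giving the bicyclo[3.2.1]octane. At C8 the short tether lets C15 reach only the face of the diazo carbon syn to the C9 side chain, and the anti-periplanar shift inverts C8, placing C14 cis to C11 and C15 trans (lactone cis-fused to ring C, as in the target); C13 is fixed by the bridge. Selectivity is needed for C–C migration over epoxide closure and over 1,2-hydride shift from C9, which the ring strain of the cyclobutanone, a non-protic oxophilic catalyst and slow addition at low temperature should secure.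

Step 21
Reactants: 32 tetracyclic β-keto lactone
Product: 33 1,6-diol
Conditions: H2 (1 atm), Pd(OH)2/C, EtOAc/EtOH, rt
Reagents that add atoms: none
Why: Heterogeneous hydrogenation saturates the C2=C3 ring alkene and hydrogenolyses both benzyl ethers in one operation, creating no stereocentre.

Step 22
Reactants: 33 1,6-diol
Product: 34 1,6-diacetate
Conditions: Ac2O, pyridine, DMAP (cat.), CH2Cl2, rt
Reagents that add atoms: acetic anhydride, CC(=O)OC(C)=O
Why: DMAP-catalysed acylation esterifies both free hydroxyls while O19 stays silylated.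

Step 23
Reactants: 34 1,6-diacetate
Product: 36 16-methylene enone, via Mannich base 35 (not isolated)
Conditions: (CH2O)n, N-methylanilinium trifluoroacetate, THF, 65 °C
Reagents that add atoms: formaldehyde (as paraformaldehyde), C=O
Why: Mannich reaction followed by β-elimination of the amine (acid-mediated α-methylenation) can occur only at C16, the single enolisable α-carbon of the C15 ketone, and the mildly acidic conditions spare the acetates.

Step 24
Reactants: 36 16-methylene enone
Product: 37 target CNP0370815.4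
Conditions: HF·pyridine, THF/pyridine, 0 °C to rt
Reagents that add atoms: none
Why: Fluoride-mediated desilylation frees the C19 hydroxyl without touching the acetates, the lactone or the exocyclic enone.

**Compound list**

1 | 2-(benzyloxy)acetaldehyde | O=CCOCc1ccccc1 | starting material
2 | 2-(triphenylphosphoranylidene)propanal | CC(C=O)=P(c1ccccc1)(c1ccccc1)c1ccccc1 | starting material
3 | (E)-4-(benzyloxy)-2-methylbut-2-enal | O=C/C(C)=C/COCc1ccccc1 | intermediate
4 | (E)-1-(dimethylamino)-3-(tert-butyldimethylsilyloxy)buta-1,3-diene | CN(C)/C=C/C(=C)O[Si](C)(C)C(C)(C)C | starting material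
5 | Diels–Alder adduct: 6-(benzyloxymethyl)-2-(dimethylamino)-1-methyl-4-(tert-butyldimethylsilyloxy)cyclohex-3-ene-1-carbaldehyde (CHO trans to CH2OBn, cis to NMe2) | CC(C)(C)[Si](C)(C)OC1=C[C@H](N(C)C)[C@](C)(C=O)[C@@H](COCc2ccccc2)C1 | intermediate
6 | amino alcohol silyl enol ether (primary alcohol from 5) | CC(C)(C)[Si](C)(C)OC1=C[C@H](N(C)C)[C@](C)(CO)[C@@H](COCc2ccccc2)C1 | intermediate
7 | ring A enone alcohol: 5-(benzyloxymethyl)-4-(hydroxymethyl)-4-methylcyclohex-2-en-1-one (CH2OBn cis to the C4 methyl) | O=C1C=C[C@](C)(CO)[C@@H](COCc2ccccc2)C1 | intermediate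
8 | ring A enone TBDPS ether | O=C1C=C[C@](C)(CO[Si](c2ccccc2)(c2ccccc2)C(C)(C)C)[C@@H](COCc2ccccc2)C1 | intermediate
9 | hexa-1,5-diene | C=CCCC=C | starting material
10 | trichloroacetyl chloride | ClC(Cl)(Cl)C(Cl)=O | starting material
11 | dichloroketene | ClC(Cl)=C=O | intermediate
12 | 3-(but-3-enyl)-2,2-dichlorocyclobutanone (racemic) | C=CCCC1CC(=O)C1(Cl)Cl | intermediate
13 | 3-(but-3-enyl)cyclobutanone | C=CCCC1CC(=O)C1 | intermediate
14 | cis-3-(but-3-enyl)cyclobutanol | C=CCC[C@H]1C[C@@H](O)C1 | intermediate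
15 | cis-3-(but-3-enyl)cyclobutyl pivalate | C=CCC[C@H]1C[C@@H](OC(=O)C(C)(C)C)C1 | intermediate
16 | allyl methyl carbonate | C=CCOC(=O)OC | starting material
17 | (E)-5-[cis-3-(pivaloyloxy)cyclobutyl]pent-2-enyl methyl carbonate | COC(=O)OC/C=C/CC[C@H]1C[C@@H](OC(=O)C(C)(C)C)C1 | intermediate
18 | cross-conjugated trimethylsilyl dienol ether of 8 | C[Si](C)(C)OC=1C=C[C@](C)(CO[Si](c2ccccc2)(c2ccccc2)C(C)(C)C)[C@@H](COCc2ccccc2)C=1 | intermediate
19 | C10-allylated enone (C9 bears vinyl and the cyclobutylethyl chain; C10–H, major epimer with C9 trans to C6) | O=C1C=C[C@](C)(CO[Si](c2ccccc2)(c2ccccc2)C(C)(C)C)[C@@H](COCc2ccccc2)[C@@H]1[C@@H](C=C)CC[C@H]1C[C@@H](OC(=O)C(C)(C)C)C1 | intermediate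
20 | C10-quaternary β-hydroxy enone (C20 hydroxymethyl trans to C6) | O=C1C=C[C@](C)(CO[Si](c2ccccc2)(c2ccccc2)C(C)(C)C)[C@@H](COCc2ccccc2)[C@@]1(CO)[C@@H](C=C)CC[C@H]1C[C@@H](OC(=O)C(C)(C)C)C1 | intermediate
21 | 1,20-diol (O1 cis to C9) | O[C@H]1C=C[C@](C)(CO[Si](c2ccccc2)(c2ccccc2)C(C)(C)C)[C@@H](COCc2ccccc2)[C@@]1(CO)[C@@H](C=C)CC[C@H]1C[C@@H](OC(=O)C(C)(C)C)C1 | intermediate
22 | 1,20-O-benzylidene acetal (phenyl equatorial) | c1ccc(cc1)[C@H]2O[C@H]3C=C[C@](C)(CO[Si](c4ccccc4)(c4ccccc4)C(C)(C)C)[C@@H](COCc4ccccc4)[C@@]3(CO2)[C@@H](C=C)CC[C@H]4C[C@@H](OC(=O)C(C)(C)C)C4 | intermediate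
23 | B-alkyl-9-BBN (boron on C7) | c1ccc(cc1)[C@H]2O[C@H]3C=C[C@](C)(CO[Si](c4ccccc4)(c4ccccc4)C(C)(C)C)[C@@H](COCc4ccccc4)[C@@]3(CO2)[C@@H](CCB4C5CCCC4CCC5)CC[C@H]4C[C@@H](OC(=O)C(C)(C)C)C4 | intermediate
24 | C7 primary alcohol (acetal and pivalate intact) | c1ccc(cc1)[C@H]2O[C@H]3C=C[C@](C)(CO[Si](c4ccccc4)(c4ccccc4)C(C)(C)C)[C@@H](COCc4ccccc4)[C@@]3(CO2)[C@@H](CCO)CC[C@H]4C[C@@H](OC(=O)C(C)(C)C)C4 | intermediate
25 | triol (C7–OH, C20–OH, cyclobutanol) with O1 benzyl ether | c1ccccc1CO[C@H]1C=C[C@](C)(CO[Si](c2ccccc2)(c2ccccc2)C(C)(C)C)[C@@H](COCc2ccccc2)[C@@]1(CO)[C@@H](CCO)CC[C@H]1C[C@@H](O)C1 | intermediate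
26 | lactol (C7 hemiacetal, anomeric mixture) | c1ccccc1CO[C@H]1C=C[C@](C)(CO[Si](c2ccccc2)(c2ccccc2)C(C)(C)C)[C@@H](COCc2ccccc2)[C@@]1(COC(O)C2)[C@@H]2CC[C@H]1C[C@@H](O)C1 | intermediate
27 | spiro 7,20-δ-lactone with cyclobutanol | c1ccccc1CO[C@H]1C=C[C@](C)(CO[Si](c2ccccc2)(c2ccccc2)C(C)(C)C)[C@@H](COCc2ccccc2)[C@@]1(COC(=O)C2)[C@@H]2CC[C@H]1C[C@@H](O)C1 | intermediate
28 | α-trifluoroacetyl lactone O-trifluoroacetate (C8 epimers) | c1ccccc1CO[C@H]1C=C[C@](C)(CO[Si](c2ccccc2)(c2ccccc2)C(C)(C)C)[C@@H](COCc2ccccc2)[C@@]1(COC(=O)C2C(=O)C(F)(F)F)[C@@H]2CC[C@H]1C[C@@H](OC(=O)C(F)(F)F)C1 | intermediate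
29 | α-diazo lactone cyclobutanol | c1ccccc1CO[C@H]1C=C[C@](C)(CO[Si](c2ccccc2)(c2ccccc2)C(C)(C)C)[C@@H](COCc2ccccc2)[C@@]1(COC(=O)C2=[N+]=[N-])[C@@H]2CC[C@H]1C[C@@H](O)C1 | intermediate
30 | α-diazo lactone cyclobutanone | c1ccccc1CO[C@H]1C=C[C@](C)(CO[Si](c2ccccc2)(c2ccccc2)C(C)(C)C)[C@@H](COCc2ccccc2)[C@@]1(COC(=O)C2=[N+]=[N-])[C@@H]2CCC1CC(=O)C1 | intermediate
31 | β-oxido diazonium adduct (bicyclo[4.1.1]octane; oxygen bound to scandium) | c1ccccc1CO[C@H]1C=C[C@](C)(CO[Si](c2ccccc2)(c2ccccc2)C(C)(C)C)[C@@H](COCc2ccccc2)[C@@]1(COC(=O)[C@@]2([N+]#N)[C@@]3([O-])C[C@@H]4C3)[C@@H]2CC4 | intermediate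
32 | tetracyclic β-keto lactone (15-oxo-7,20-olide; 1,6-di-O-benzyl, 19-O-TBDPS, 2-ene) | C1C(=O)[C@]23C[C@H]1CC[C@H]2[C@@]1(COC3=O)[C@@H](OCc4ccccc4)C=C[C@](C)(CO[Si](c4ccccc4)(c4ccccc4)C(C)(C)C)[C@H]1COCc4ccccc4 | intermediate
33 | 1,6-diol (ring A saturated) | C1C(=O)[C@]23C[C@H]1CC[C@H]2[C@@]1(COC3=O)[C@@H](O)CC[C@](C)(CO[Si](c4ccccc4)(c4ccccc4)C(C)(C)C)[C@H]1CO | intermediate
34 | 1,6-diacetate | C1C(=O)[C@]23C[C@H]1CC[C@H]2[C@@]1(COC3=O)[C@@H](OC(C)=O)CC[C@](C)(CO[Si](c4ccccc4)(c4ccccc4)C(C)(C)C)[C@H]1COC(C)=O | intermediate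
35 | Mannich base (N-methylanilinomethyl at C16, C16 epimers) | CN(c5ccccc5)CC1C(=O)[C@]23C[C@H]1CC[C@H]2[C@@]1(COC3=O)[C@@H](OC(C)=O)CC[C@](C)(CO[Si](c4ccccc4)(c4ccccc4)C(C)(C)C)[C@H]1COC(C)=O | intermediate
36 | 16-methylene enone, 19-O-TBDPS | C=C1C(=O)[C@]23C[C@H]1CC[C@H]2[C@@]1(COC3=O)[C@@H](OC(C)=O)CC[C@](C)(CO[Si](c4ccccc4)(c4ccccc4)C(C)(C)C)[C@H]1COC(C)=O | intermediate
37 | CNP0370815.4 | C=C1C(=O)[C@]23C[C@H]1CC[C@H]2[C@@]1(COC3=O)[C@@H](OC(C)=O)CC[C@](C)(CO)[C@H]1COC(C)=O | target

**Step count and risks**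

Total step count: 24. Longest linear sequence: 19 steps (steps 1–4 and 10–24); the five-step branch to carbonate 17 (steps 5–9) joins at step 11.

Steps most likely to fail:

1. Step 20 (proposed new method). The bridged transition state may be too strained for the diazo carbon to reach the ketone, so that acid-induced loss of nitrogen with 1,2-hydride shift from C9, or oxygen closure to a spiro-epoxide, takes over. The fallback uses the classical Tiffeneau–Demjanov sequence and sets out from 27. The lactone enolate is nitrated at C8 (KOt-Bu, isoamyl nitrate, THF, −40 °C) to the α-nitro lactone F1. The cyclobutanol is oxidised with Dess–Martin periodinane to the nitro keto lactone F2. Et3N closes the intramolecular Henry adduct F3, and Zn in AcOH reduces the nitro group to the β-amino alcohol F4. NaNO2 in aqueous AcOH at 0 °C then generates the same diazonium as in step 20, and the ring expansion returns the route to 32.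

2. Step 11. The hindered α'-enolate may be protonated before it is allylated, or the allyl–iridium intermediate may be attacked at its unsubstituted terminus, which would erode conversion and branched selectivity. The fallback sets out from 8 and 15. Ozonolysis of 15 (O3, CH2Cl2, −78 °C; PPh3) gives 3-[cis-3-(pivaloyloxy)cyclobutyl]propanal F5. Aldol addition of the lithium α'-enolate of 8 gives the β-hydroxy ketone F6, and MsCl/Et3N followed by DBU dehydrates it to the (E)-alkylidene dienone F7. Copper-catalysed asymmetric conjugate addition of vinylmagnesium bromide (CuBr·SMe2, Josiphos-type ferrocenyl diphosphine, t-BuOMe, −78 °C) at the exocyclic β-carbon C9 then returns the route to 19.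

3. Step 2. The trisubstituted enal may react slowly and with poor facial discrimination at the chiral Lewis acid. The fallback replaces catalyst control by auxiliary control and sets out from 3. A thermal Diels–Alder reaction with the chiral 1-amino-3-siloxy diene F8 (toluene, rt to 40 °C) gives the cycloadduct F9. LiAlH4 reduction gives the amino alcohol F10, and 1 M HCl in THF eliminates the auxiliary and returns the route to 7.

**Further compounds**

F1 | step 20 | α-nitro lactone (C8 epimers) | c1ccccc1CO[C@H]1C=C[C@](C)(CO[Si](c2ccccc2)(c2ccccc2)C(C)(C)C)[C@@H](COCc2ccccc2)[C@@]1(COC(=O)C2[N+](=O)[O-])[C@@H]2CC[C@H]1C[C@@H](O)C1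
F2 | step 20 | nitro keto lactone | c1ccccc1CO[C@H]1C=C[C@](C)(CO[Si](c2ccccc2)(c2ccccc2)C(C)(C)C)[C@@H](COCc2ccccc2)[C@@]1(COC(=O)C2[N+](=O)[O-])[C@@H]2CCC1CC(=O)C1
F3 | step 20 | intramolecular Henry adduct | c1ccccc1CO[C@H]1C=C[C@](C)(CO[Si](c2ccccc2)(c2ccccc2)C(C)(C)C)[C@@H](COCc2ccccc2)[C@@]1(COC(=O)[C@@]2([N+](=O)[O-])[C@@]3(O)C[C@@H]4C3)[C@@H]2CC4
F4 | step 20 | β-amino alcohol | c1ccccc1CO[C@H]1C=C[C@](C)(CO[Si](c2ccccc2)(c2ccccc2)C(C)(C)C)[C@@H](COCc2ccccc2)[C@@]1(COC(=O)[C@@]2(N)[C@@]3(O)C[C@@H]4C3)[C@@H]2CC4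
F5 | step 11 | 3-[cis-3-(pivaloyloxy)cyclobutyl]propanal | O=CCC[C@H]1C[C@@H](OC(=O)C(C)(C)C)C1
F6 | step 11 | β-hydroxy ketone (aldol adduct at C10, diastereomer mixture) | O=C1C=C[C@](C)(CO[Si](c2ccccc2)(c2ccccc2)C(C)(C)C)[C@@H](COCc2ccccc2)C1C(O)CC[C@H]1C[C@@H](OC(=O)C(C)(C)C)C1
F7 | step 11 | (E)-alkylidene dienone | O=C1C=C[C@](C)(CO[Si](c2ccccc2)(c2ccccc2)C(C)(C)C)[C@@H](COCc2ccccc2)/C1=C\CC[C@H]1C[C@@H](OC(=O)C(C)(C)C)C1
F8 | step 2 | (E)-1-[(2S,5S)-2,5-diphenylpyrrolidin-1-yl]-3-(tert-butyldimethylsilyloxy)buta-1,3-diene | C=C(O[Si](C)(C)C(C)(C)C)/C=C/N1[C@H](c2ccccc2)CC[C@H]1c1ccccc1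
F9 | step 2 | auxiliary-bearing cycloadduct aldehyde | CC(C)(C)[Si](C)(C)OC1=C[C@H](N2[C@H](c3ccccc3)CC[C@H]2c2ccccc2)[C@](C)(C=O)[C@@H](COCc2ccccc2)C1
F10 | step 2 | auxiliary-bearing amino alcohol | CC(C)(C)[Si](C)(C)OC1=C[C@H](N2[C@H](c3ccccc3)CC[C@H]2c2ccccc2)[C@](C)(CO)[C@@H](COCc2ccccc2)C1
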